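The run was to last 40 h, so I reckoned that time in halvings of the substrate.

| flask | left-handed substrate | right-handed substrate | reagent | remark | time |
|---|---|---|---|---|---|
| zeta | 0.010 M | 0.010 M | 0.056 M | run made earlier |  |
| gamma | 0.010 M | 0.010 M | 0.088 M | run made earlier |  |
| flask | 0.010 M | 0.010 M | 0.0400 M |  | 40 h |

| run | time / h | left-handed product / % | right-handed product / % | left-handed substrate / % |
|---|---|---|---|---|
| zeta | 4.00 | 15 | 1 | 40 |
| zeta | 6.00 | 17 | 5 | 32 |
| zeta | 8.00 | 24 | 10 | 34 |
| zeta | 15.0 | 33 | 11 | 27 |
| zeta | 20.0 | 33 | 20 | 23 |
| zeta | 30.0 | 41 | 30 | 14 |
| zeta | 50.0 | 49 | 40 | 5 |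
| gamma | 6.00 | 27 | 4 | 30 |
| gamma | 15.0 | 43 | 18 | 19 |
| gamma | 20.0 | 44 | 21 | 10 |
| gamma | 30.0 | 49 | 35 | 7 |
| gamma | 40.0 | 51 | 45 | 3 |
| gamma | 50.0 | 50 | 49 | 6 |

(scatter of a reading: 2 percentage points)

- reagent is single-handed; left-handed substrate and right-handed substrate are mirror images of each other, charged as a racemate, each of them at the stated concentration
- steps thought possible: reagent <-> dormant form; left-handed product <-> right-handed product; reagent + right-handed substrate -> right-handed product; reagent + left-handed substrate -> left-handed product; left-handed substrate <-> right-handed substrate
- an excess is the difference of the two amounts in percent of their sum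
- an excess is below zero if the other one leads
- the handed part of reagent does not stay in what it makes, so the products of the two hands are mirror images too

- excess of left-handed product over right-handed product in the product at 50 min
- excess of left-handed product over right-handed product in the product at 40 h
- part of the left-handed substrate and right-handed substrate charged together that has reacted at 40 h

By difference, the two substrates stayed about equal in most readings of both runs, so I let one curve stand for both. In zeta, the run nearer this flask in reagent charge, the reading of the left-handed substrate fell from its even share to 5% at 50.0 h. Reading that as a pseudo-first-order decay against the reagent charge gave D = 50.6 M·min, the reagent molarity times the time that halves the remaining substrate. Then n = ct/D halvings pass in time t, where c is the charge less what the substrate has taken. The two substrates together were 0.0200 M, and I bracketed the part reacted: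

Ceiling, c at the charge: n = 1.90, reacted 73.2%

Floor, c less all the substrate: n = 0.949, reacted 48.2%

Tighter floor, c less that ceiling's share: c = 0.0254 M, n = 1.20, reacted 56.6%

Tighter ceiling, c midway between the charge and what that floor leaves: c = 0.0343 M, n = 1.63, reacted 67.7%

The forecast put 65% reacted inside that bracket, with excesses of 89% and 11%, holding that “the reagent takes almost only the left-handed substrate”.

The flask gave 64.7% reacted, with excesses of 92.7% at 50 min and 11.1% at 40 h.

    reagent ⇌ dormant form (K = 0.150, k = 0.0530 h⁻¹)
    left-handed product ⇌ right-handed product (k = 0.0670 h⁻¹)
    reagent + right-handed substrate → right-handed product (k = 0.0180 M⁻¹ h⁻¹)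
    reagent + left-handed substrate → left-handed product (k = 1.90 M⁻¹ h⁻¹)
    left-handed substrate ⇌ right-handed substrate (k = 0.390 h⁻¹)

At 40.0 h the slowest mode of this flask had a half-life of 25.3 h, shorter than the run, whose length was 1.58 such half-lives. The 35.3% of substrate left in this flask is 1.50 halvings, which through D corresponds to a reckoned c of 0.0316 M. The neighbouring flask charged with 0.068 M of reagent counts 3.23 halvings at its charge, a ceiling of 89.3%, and it stood at 83.5% reacted.

(The numbers in the tables are simulated with made-up constants; noise was put on by code.)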